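**Plan**
1. Ring numbering of the target: C1 and C4 are the carbonyl carbons, C2 carries the nonadecyl chain. The quinone is taken back to 2-nonadecylhydroquinone by an oxidation-level change.
2. The hydroquinone ring is cut at C4–C5 (electrocyclic key step) and then at C1–C6 (vinyl Grignard addition). The para-dioxygenated six-membered ring with one substituent thus splits into a four-carbon cyclobutenone (C1–C4, both oxygens, the chain) and a two-carbon ethenyl unit (C5, C6).
3. The C2–chain bond is cut last, back to nonadecylmagnesium bromide and diisopropyl squarate, whose four-membered ring supplies C1–C4.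
4. Forward: the chain is joined to the squarate ring (step 1), reduction and hydrolysis give the monoalkyl cyclobutenedione (step 2), the ethenyl group is added (step 3), thermolysis opens the four-membered ring and closes the only new ring, the six-membered one (step 4), and oxidation gives the quinone (step 5).
5. Stereochemistry: the target has no stereocentre and no stereogenic double bond. The carbinol centres on the way are racemic and are erased in steps 2 and 4.

Key step: step 4

Assumption: the target SMILES contains no stereo element, so the achiral quinone itself is the required single stereoisomer and racemic intermediates are sufficient.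

**Step 1**
Reactants: 1 1-bromononadecane; 2 diisopropyl squarate
Product: 4 4-hydroxy-2,3-diisopropoxy-4-nonadecylcyclobut-2-en-1-one (racemic), via nonadecylmagnesium bromide 3 (not isolated)
Conditions: Mg, cat. I2, THF, 45 °C; then 2, THF, −78 °C; sat. aq. NH4Cl, −78 °C → rt
Reagents that add atoms: none
Why: Grignard formation followed by 1,2-addition of the primary alkylmagnesium bromide to one of the two equivalent carbonyls of the squarate ester at −78 °C should stop at the mono-adduct because the remaining carbonyl is then a vinylogous ester flanked by an alkoxide, and the new carbinol centre is formed racemic and is of no consequence.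

**Step 2**
Reactants: 4 4-hydroxy-2,3-diisopropoxy-4-nonadecylcyclobut-2-en-1-one
Product: 6 3-nonadecylcyclobut-3-ene-1,2-dione, via cyclobutenediol 5 (not isolated)
Conditions: DIBAL-H (2.5 equiv), THF, −78 → 0 °C; then 3 M aq. HCl, CH2Cl2, 0 °C → rt
Reagents that add atoms: water, O (supplies both carbonyl oxygens of 6)
Why: In a Stork–Danheiser-type reduction–hydrolysis, DIBAL-H adds 1,2 to the vinylogous ester carbonyl so that each carbinol carbon of diol 5 is allylic to an isopropoxy-bearing alkene carbon, and aqueous acid then ionises each carbinol to an alkoxy-stabilised allyl cation that water captures at the alkoxy carbon with loss of propan-2-ol, which moves both carbonyls onto the former enol ether carbons and leaves the C=C between the alkyl-bearing and the hydrogen-bearing carbon.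

**Step 3**
Reactants: 6 3-nonadecylcyclobut-3-ene-1,2-dione; 7 vinylmagnesium bromide
Product: 8 4-ethenyl-4-hydroxy-3-nonadecylcyclobut-2-en-1-one (racemic)
Conditions: 7 (1.1 equiv, added slowly), THF, −78 °C; sat. aq. NH4Cl at −78 °C
Reagents that add atoms: none
Why: Vinyl Grignard 1,2-addition at −78 °C should take place at the carbonyl next to the alkyl-bearing carbon, since the other carbonyl is deactivated by donation from the β-alkyl group, and the racemic carbinol centre as well as any adduct at the other carbonyl is inconsequential because both lead to the same hydroquinone in step 4.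

**Step 4**
Reactants: 8 4-ethenyl-4-hydroxy-3-nonadecylcyclobut-2-en-1-one
Product: 11 2-nonadecylbenzene-1,4-diol, via dienylketene 9 (not isolated), via cyclohexadienone 10 (not isolated)
Conditions: degassed p-xylene (0.02 M), 138 °C, Ar
Reagents that add atoms: none
Why: Heating triggers thermal conrotatory 4π-electrocyclic opening of the cyclobutenone C(=O)–C(OH) bond to dienylketene 9, which undergoes thermal disrotatory 6π-electrocyclisation in which the ketene carbon bonds to the terminal CH2 of the ethenyl group (C4–C5 of the target ring), and the resulting 2,4-cyclohexadienone 10 enolises to the aromatic hydroquinone. The closest known reaction type is the Moore–Liebeskind thermal ring expansion of 4-alkenyl-4-hydroxycyclobutenones to hydroquinones. The single ring formed, the six-membered carbocycle, closes by 6π-electrocyclisation of a ketene-terminated triene, driven by release of four-ring strain and by aromatisation. No stereocentre is created and the racemic carbinol centre of 8 is destroyed. The selectivity needed is torquoselectivity in the ring opening: the electron-donating hydroxyl on the carbinol carbon rotates outward, which turns the ethenyl group inward, cis to the ketene arm, so that the hydroxyl is held away from the ketene and the two reacting termini are within bonding distance. Site selectivity does not arise, because the monoalkyl hydroquinone is the same whichever ring carbonyl carried the ethenyl group.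

**Step 5**
Reactants: 11 2-nonadecylbenzene-1,4-diol
Product: 12 2-nonadecylcyclohexa-2,5-diene-1,4-dione (2-nonadecyl-1,4-benzoquinone)
Conditions: Ag2O (2 equiv), Na2SO4, Et2O, rt
Reagents that add atoms: none
Why: Silver(I) oxide effects the two-electron oxidation of the hydroquinone to the p-benzoquinone under neutral anhydrous conditions (hydroquinone-to-quinone oxidation), to which the saturated chain is inert.

**Compound list**
1 | 1-bromononadecane | CCCCCCCCCCCCCCCCCCCBr | starting material
2 | diisopropyl squarate (3,4-diisopropoxycyclobut-3-ene-1,2-dione) | CC(C)OC1=C(OC(C)C)C(=O)C1=O | starting material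
3 | nonadecylmagnesium bromide | CCCCCCCCCCCCCCCCCCC[Mg]Br | intermediate (not isolated)
4 | 4-hydroxy-2,3-diisopropoxy-4-nonadecylcyclobut-2-en-1-one, racemic | CCCCCCCCCCCCCCCCCCCC1(O)C(OC(C)C)=C(OC(C)C)C1=O | intermediate
5 | 3,4-diisopropoxy-1-nonadecylcyclobut-3-ene-1,2-diol, racemic mixture of diastereomers | CCCCCCCCCCCCCCCCCCCC1(O)C(O)C(OC(C)C)=C1OC(C)C | intermediate (not isolated)
6 | 3-nonadecylcyclobut-3-ene-1,2-dione | O=C1C=C(CCCCCCCCCCCCCCCCCCC)C1=O | intermediate
7 | vinylmagnesium bromide | C=C[Mg]Br | starting material
8 | 4-ethenyl-4-hydroxy-3-nonadecylcyclobut-2-en-1-one, racemic | C=CC1(O)C(CCCCCCCCCCCCCCCCCCC)=CC1=O | intermediate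
9 | (3E)-4-hydroxy-3-nonadecylhexa-1,3,5-trien-1-one (ethenyl cis to the ketene arm) | O=C=C/C(CCCCCCCCCCCCCCCCCCC)=C(/O)C=C | intermediate (not isolated)
10 | 4-hydroxy-3-nonadecylcyclohexa-2,4-dien-1-one | O=C1CC=C(O)C(CCCCCCCCCCCCCCCCCCC)=C1 | intermediate (not isolated)
11 | 2-nonadecylbenzene-1,4-diol | Oc1ccc(O)c(CCCCCCCCCCCCCCCCCCC)c1 | intermediate
12 | 2-nonadecylcyclohexa-2,5-diene-1,4-dione | CCCCCCCCCCCCCCCCCCCC1=CC(=O)C=CC1=O | target

**Totals**
Total step count: 5. Longest linear sequence: 5 steps (1/2 → 4 → 6 → 8 → 11 → 12).

**Steps most likely to fail**

Step 2. The hydride may fail to add cleanly in 1,2-fashion to the carbonyl of 4, which is deactivated by two oxygen donors and sits next to an alkoxide. Slow reduction, conjugate reduction or reversal of the tertiary alkoxide would then let the acid treatment deliver isopropoxy-bearing diones and not 6. The fallback reverses the order of the two nucleophiles. Setting out from 2, lithium tri-tert-butoxyaluminium hydride (THF, −78 °C) would reduce one of the two equivalent, most reactive carbonyls to the alkoxide of 4-hydroxy-2,3-diisopropoxycyclobut-2-en-1-one F1. Grignard reagent 3 would then be added in the same flask to the remaining carbonyl. This gives the dialkoxide of diol 5, where the route is rejoined and acid hydrolysis leads on to 6.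

Step 3. The basic vinyl Grignard reagent may deprotonate the chain CH2 that is vinylogously activated by the dione, add in conjugate fashion to the unsubstituted ring CH, or add a second time; each process erodes 8. The fallback brings in the two carbons as an acetylide and adjusts the oxidation level afterwards. Setting out from 6, ethynylmagnesium bromide (THF, −78 °C), which is less basic and adds strictly 1,2, would give 4-ethynyl-4-hydroxy-3-nonadecylcyclobut-2-en-1-one F2. Lindlar semihydrogenation of the terminal alkyne (H2, Pd/CaCO3–Pb, quinoline, EtOAc, rt) would then return the route at 8.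

Step 4. The dienylketene may be consumed before it cyclises, either by addition of the free hydroxyl to the ketene (lactonisation after inward rotation of the hydroxyl) or by intermolecular ketene reactions. The fallback masks the hydroxyl so that only the electrocyclic path remains. Setting out from 8, 1-(trimethylsilyl)imidazole (CH2Cl2, rt) would give 4-ethenyl-3-nonadecyl-4-[(trimethylsilyl)oxy]cyclobut-2-en-1-one F3. Thermolysis in degassed p-xylene should give 3-nonadecyl-4-[(trimethylsilyl)oxy]phenol F4 by the same ring opening and ring closure. Methanolysis of the silyl ether (cat. HCl, MeOH, rt, Ar) would bring the route back at 11.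

**Further compounds**
F1 | step 2 | 4-hydroxy-2,3-diisopropoxycyclobut-2-en-1-one | CC(C)OC1=C(OC(C)C)C(=O)C1O
F2 | step 3 | 4-ethynyl-4-hydroxy-3-nonadecylcyclobut-2-en-1-one | C#CC1(O)C(CCCCCCCCCCCCCCCCCCC)=CC1=O
F3 | step 4 | 4-ethenyl-3-nonadecyl-4-[(trimethylsilyl)oxy]cyclobut-2-en-1-one | C=CC1(O[Si](C)(C)C)C(CCCCCCCCCCCCCCCCCCC)=CC1=O
F4 | step 4 | 3-nonadecyl-4-[(trimethylsilyl)oxy]phenol | C[Si](C)(C)Oc1ccc(O)cc1CCCCCCCCCCCCCCCCCCC
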